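Hold on to the count of step 1: each G formed costs one D and one Z and brings one X, so [D] plus [G] stays at the charge of D, and [X] equals [G].

    D + Z ⇌ G + X (K1 = 1.6, k1 = 0.0595 M⁻¹ s⁻¹)
    Q ⇌ Z, rate k2*(cs2 - [Z]) while solid is left; crystals form when [Z] > cs2 (cs2 = 1.9 mM, k2 = 0.00281 s⁻¹)

all flasks: Q 1.50 equiv; time 25 min

| charge | D |
|---|---|
| north-east | 5.0 mM |
| north | 10 mM |
| south | 20 mM |

* amount of G at the end, in percent of the D charged for north-east, north, south, in this order
* how that number moves from the first to the last of them (hardly changes / rises all the way / falls, then rises / rises, then falls / falls all the way)

- solid, in amounts per volume of the solution: Q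
- at the start none of Q is in solution
- "hardly changes" means that all values lie within two and a half points (for a concentration: within two and a half percent of the largest)
- run time (north-east): 25 min

Start from Z, which step 1 spends and Q replaces. Where the two balance, k2 times (cs2 − [Z]) equals k1[D][Z], which rearranges to a standing level [Z] = cs2/(1 + h), with h = k1[D]/k2. Call h the drain ratio, the pull of D on Z set against the refilling from Q; for north-east as charged it is 0.106. Z climbs from nothing towards that level with the time constant 1/(k2(1 + h)), which for north-east is 5.36 min, shorter than the run. So treat D as pseudo-first-order at k1 times the standing [Z], and take that time constant off the run. This is the first round; for the second, put the first answer back in by using the charge of D less half of what was converted.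

| flask | h | standing [Z] | G, first round | G, second round |
|---|---|---|---|---|
| north-east | 0.106 | 1.72 mM | 11.3 % | 11.4 % |
| north | 0.212 | 1.57 mM | 10.6 % | 10.7 % |
| south | 0.423 | 1.33 mM | 9.45 % | 9.55 % |

Read the second column first: h grows by a factor of 4.00 from north-east to south, yet the standing [Z] falls by a factor of just 1.29. Then compare the last two columns: the second round moves south by 0.1 percentage points, so stop there. Check the solid in north-east, where the reckoning puts 2.29 mM into solution and product against 7.50 mM of Q charged. Check the way back too: for the end of south the reckoning puts it at 9.18 % of the forward rate, so leave it out and expect south to come out slightly high. Commit to the last column, a fall of 1.8 points, inside the 2.5 points of "hardly changes".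

The forecast gave 11.3 %, 10.5 % and 9.4 %, hardly changes, saying “the yield drifts down by only about 2 points”.

The simulation gives 11.3 %, 10.6 % and 9.31 %, so the amount of G hardly changes. South holds 91 % of its D at 25.0 min, with [Z] reading 1.38 mM. Put that D of south into the drain ratio, scaling the north-east value by the charges, and h becomes 0.384, which gives a standing [Z] of 1.37 mM against that reading of 1.38 mM.

Its constants belong to no real substance, and the outcome is calculated.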